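**Retrosynthetic overview**

1. The last C–C disconnection is the C3–C4 bond of the (2Z,6E)-nona-2,6-dienoic acid chain, between the vinylic CH of the acrylic acid and its allylic CH2. It gives primary homoallylic bromide 16 (chromene fragment A) and 2-(4-methylpent-3-enyl)acrylic acid as its N-(quinolin-8-yl) amide 25 (fragment B).
2. Enabling feature: the vinylic C3–H bond cis to the carboxyl carbon C1. With C1 as the quinolin-8-yl amide, the two nitrogens hold iron so that only this C–H can close a five-membered ferracycle (Fe, N, C1, C2, C3). This turns the acceptor carbon C3 into a nucleophile and delivers the alkyl group cis to the carboxyl, i.e. the 2Z olefin.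
3. Fragment A: (R)-linalool supplies chromene C2 with its methyl group, C3 (its vinyl group) and the side chain up to the trisubstituted olefin. SNAr O-arylation, Wittig methylenation and ring-closing metathesis close the pyran ring, the only ring formed (the benzene ring is bought).
4. The side chain is then grown by (E)-selective allylic oxidation of the terminal methyl group, methylenation, terminal hydroboration and bromination. Fragment B comes from phosphonoacetate alkylation and Horner–Wadsworth–Emmons methylenation.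
5. After the coupling the amide is cleaved to the acid through its N-Boc derivative and the phenol is desilylated.

Key step: step 14

Assumption: (R)-(−)-linalool is used in high enantiomeric purity and its tertiary C–O bond is never broken; after step 3 the chromene is kept from UV light and prolonged heating, since reversible electrocyclic opening of the pyran ring would racemise C2.

**Route**

Step 1
Reactants: 1 (R)-(−)-linalool; 2 5-bromo-2-fluoro-3-methylbenzaldehyde
Product: 4 (R)-5-bromo-2-[(3,7-dimethylocta-1,6-dien-3-yl)oxy]-3-methylbenzaldehyde, via potassium (R)-linaloolate 3 (not isolated)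
Conditions: KH, THF, 0 °C; then 2, THF/DMF, 0 °C to rt
Reagents that add atoms: none
Why: Nucleophilic aromatic substitution (SNAr) of the fluoride, activated by the ortho formyl group and the para bromine, by the tertiary alkoxide; the C–O bond of linalool is not broken, so the (R) centre of 1 passes into 4 unchanged.

Step 2
Reactants: 4 (R)-5-bromo-2-[(3,7-dimethylocta-1,6-dien-3-yl)oxy]-3-methylbenzaldehyde
Product: 5 (R)-5-bromo-2-[(3,7-dimethylocta-1,6-dien-3-yl)oxy]-1-ethenyl-3-methylbenzene
Conditions: Ph3PCH3Br, KOt-Bu, THF, 0 °C to rt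
Reagents that add atoms: methyltriphenylphosphonium bromide, C[P+](c1ccccc1)(c1ccccc1)c1ccccc1.[Br-]
Why: Wittig methylenation of the aryl aldehyde with the non-stabilised ylide should give the styrene needed for ring closure without touching the stereocentre.

Step 3
Reactants: 5 (R)-5-bromo-2-[(3,7-dimethylocta-1,6-dien-3-yl)oxy]-1-ethenyl-3-methylbenzene
Product: 6 (R)-6-bromo-2,8-dimethyl-2-(4-methylpent-3-en-1-yl)-2H-chromene
Conditions: second-generation Grubbs catalyst RuCl2(=CHPh)(PCy3)(H2IMes) (3 mol %), CH2Cl2, 40 °C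
Reagents that add atoms: none
Why: Ring-closing metathesis of the styrene with the vinyl group on the quaternary carbon closes the six-membered pyran ring with loss of ethene; the catalyst should load on the unhindered styrene and cyclise faster than it engages the trisubstituted olefin.

Step 4
Reactants: 6 (R)-6-bromo-2,8-dimethyl-2-(4-methylpent-3-en-1-yl)-2H-chromene
Product: 9 (R)-2,8-dimethyl-2-(4-methylpent-3-en-1-yl)-2H-chromen-6-ol, via aryllithium 7 (not isolated), via lithium aryltrimethoxyborate 8 (not isolated)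
Conditions: t-BuLi (2.1 equiv), THF, −78 °C; B(OMe)3, −78 °C to rt; then 30% H2O2, aq. NaOH, 0 °C
Reagents that add atoms: hydrogen peroxide, OO
Why: Bromine–lithium exchange, borylation and oxidative aryl migration from boron to oxygen (boronate oxidation) should convert the aryl bromide into the phenol at low temperature, where the chromene is not at risk.

Step 5
Reactants: 9 (R)-2,8-dimethyl-2-(4-methylpent-3-en-1-yl)-2H-chromen-6-ol
Product: 10 (R)-2,8-dimethyl-2-(4-methylpent-3-en-1-yl)-6-(triisopropylsilyloxy)-2H-chromene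
Conditions: i-Pr3SiCl, imidazole, DMF, rt
Reagents that add atoms: triisopropylsilyl chloride, CC(C)[Si](Cl)(C(C)C)C(C)C
Why: Silylation of the phenol gives a base-stable silyl ether that masks the acidic OH during the ylide, borane and Grignard steps.

Step 6
Reactants: 10 (R)-2,8-dimethyl-2-(4-methylpent-3-en-1-yl)-6-(triisopropylsilyloxy)-2H-chromene
Product: 12 (E)-5-[(R)-2,8-dimethyl-6-(triisopropylsilyloxy)-2H-chromen-2-yl]-2-methylpent-2-enal, via (E)-allylic alcohol 11 (not isolated)
Conditions: SeO2 (cat.), t-BuOOH, salicylic acid (cat.), CH2Cl2, rt; then MnO2, CH2Cl2, rt on the crude mixture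
Reagents that add atoms: selenium dioxide, O=[Se]=O; tert-butyl hydroperoxide, CC(C)(C)OO
Why: Riley allylic oxidation (ene reaction, then 2,3-sigmatropic shift) of the only trisubstituted olefin should place oxygen on the terminal carbon trans to the chain, giving the (E)-allylic alcohol, and MnO2 then brings alcohol and aldehyde together as the (E)-enal.

Step 7
Reactants: 12 (E)-5-[(R)-2,8-dimethyl-6-(triisopropylsilyloxy)-2H-chromen-2-yl]-2-methylpent-2-enal
Product: 13 (R)-2,8-dimethyl-2-[(3E)-4-methylhexa-3,5-dien-1-yl]-6-(triisopropylsilyloxy)-2H-chromene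
Conditions: Ph3PCH3Br, KOt-Bu, THF, 0 °C to rt
Reagents that add atoms: methyltriphenylphosphonium bromide, C[P+](c1ccccc1)(c1ccccc1)c1ccccc1.[Br-]
Why: Wittig methylenation of the enal should give the terminal 1,3-diene with the (E) trisubstituted olefin unchanged.

Step 8
Reactants: 13 (R)-2,8-dimethyl-2-[(3E)-4-methylhexa-3,5-dien-1-yl]-6-(triisopropylsilyloxy)-2H-chromene
Product: 15 (E)-6-[(R)-2,8-dimethyl-6-(triisopropylsilyloxy)-2H-chromen-2-yl]-3-methylhex-3-en-1-ol, via B-alkyl-9-BBN 14 (not isolated)
Conditions: 9-BBN, THF, 0 °C to rt; then aq. NaOH, 30% H2O2, 0 °C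
Reagents that add atoms: hydrogen peroxide, OO
Why: Anti-Markovnikov hydroboration with bulky 9-BBN should take place only at the terminal vinyl group of the diene, sparing the trisubstituted olefin and the hindered chromene double bond, and oxidation gives the primary homoallylic alcohol.

Step 9
Reactants: 15 (E)-6-[(R)-2,8-dimethyl-6-(triisopropylsilyloxy)-2H-chromen-2-yl]-3-methylhex-3-en-1-ol
Product: 16 (R)-2-[(3E)-6-bromo-4-methylhex-3-en-1-yl]-2,8-dimethyl-6-(triisopropylsilyloxy)-2H-chromene
Conditions: CBr4, PPh3, CH2Cl2, 0 °C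
Reagents that add atoms: carbon tetrabromide, BrC(Br)(Br)Br
Why: Appel bromination of the primary alcohol under neutral conditions should give the homoallylic bromide without allylic transposition or loss of the silyl ether.

Step 10
Reactants: 17 triethyl phosphonoacetate; 18 5-bromo-2-methylpent-2-ene
Product: 20 ethyl 2-(diethoxyphosphoryl)-6-methylhept-5-enoate (racemic), via sodium phosphonoacetate 19 (not isolated)
Conditions: NaH, THF/DMF, 0 °C; then 18, 60 °C
Reagents that add atoms: none
Why: C-alkylation of the stabilised phosphonoacetate anion with the primary bromide; the new centre is racemic and is removed in the next step.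

Step 11
Reactants: 20 ethyl 2-(diethoxyphosphoryl)-6-methylhept-5-enoate
Product: 21 ethyl 6-methyl-2-methylidenehept-5-enoate
Conditions: 37% aq. CH2O, K2CO3, H2O, rt to 80 °C
Reagents that add atoms: formaldehyde, C=O
Why: Horner–Wadsworth–Emmons olefination with formaldehyde should give the 2-substituted acrylate directly.

Step 12
Reactants: 21 ethyl 6-methyl-2-methylidenehept-5-enoate
Product: 22 6-methyl-2-methylidenehept-5-enoic acid
Conditions: LiOH, THF/H2O, rt; then 1 M HCl
Reagents that add atoms: lithium hydroxide, [Li+].[OH-]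
Why: Saponification of the ethyl ester gives the acrylic acid.

Step 13
Reactants: 22 6-methyl-2-methylidenehept-5-enoic acid; 23 8-aminoquinoline
Product: 25 6-methyl-2-methylidene-N-(quinolin-8-yl)hept-5-enamide, via acid chloride 24 (not isolated)
Conditions: (COCl)2, DMF (cat.), CH2Cl2, 0 °C to rt; then 23, Et3N, CH2Cl2, 0 °C
Reagents that add atoms: none
Why: Acylation of the weakly nucleophilic 8-aminoquinoline with the acid chloride installs the N,N-bidentate directing group on the carboxyl carbon.

Step 14
Reactants: 16 (R)-2-[(3E)-6-bromo-4-methylhex-3-en-1-yl]-2,8-dimethyl-6-(triisopropylsilyloxy)-2H-chromene; 25 6-methyl-2-methylidene-N-(quinolin-8-yl)hept-5-enamide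
Product: 27 (2Z,6E)-9-[(R)-2,8-dimethyl-6-(triisopropylsilyloxy)-2H-chromen-2-yl]-6-methyl-2-(4-methylpent-3-en-1-yl)-N-(quinolin-8-yl)nona-2,6-dienamide, via bromomagnesium amidate 26 (not isolated)
Conditions: Fe(acac)3 (10 mol %), Ph2PCH2CH2PPh2 (dppe, 15 mol %), PhMgBr (slow addition), THF, 65 °C, 25 in excess over 16; then aq. NH4Cl
Reagents that add atoms: none
Why: PhMgBr deprotonates the amide N–H (26) and reduces Fe(acac)3 to a low-valent aryliron species held by the amidate and quinoline nitrogens; the only C–H bond within reach, C3–H cis to the carbonyl, is cleaved to a five-membered ferracycle (Fe, N, C1, C2, C3), which transfers one electron to bromide 16, captures the resulting primary alkyl radical and forms the C3–CH2 bond by reductive elimination. The closest known reaction type is the iron-catalysed, 8-aminoquinoline-directed C(sp2)–H alkylation of aromatic and olefinic carboxamides with primary alkyl bromides and tosylates. No ring of the product is closed (the ferracycle is a transient chelate) and no stereocentre is formed; the one stereochemical element created, the C2=C3 geometry, is fixed as Z by the chelate because the alkyl group replaces the hydrogen syn to the carbonyl. The step needs site selectivity (secured by the single cis hydrogen at C3 of the 1,1-disubstituted olefin, which also rules out a second alkylation), chemoselectivity for C–H alkylation over direct coupling of 16 with PhMgBr (slow addition of the Grignard reagent and an excess of the cheap amide 25) and retention of the (E) olefin of 16 (3-exo closure of the homoallyl radical is slow and reversible beside its capture by iron). In polarity terms the acceptor carbon C3 of the acrylamide becomes a carbon–iron nucleophile and is joined to an electrophilic sp3 carbon, so the olefin geometry and the carboxyl oxidation level arrive in the coupling itself.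

Step 15
Reactants: 27 (2Z,6E)-9-[(R)-2,8-dimethyl-6-(triisopropylsilyloxy)-2H-chromen-2-yl]-6-methyl-2-(4-methylpent-3-en-1-yl)-N-(quinolin-8-yl)nona-2,6-dienamide
Product: 30 (2Z,6E)-9-[(R)-2,8-dimethyl-6-(triisopropylsilyloxy)-2H-chromen-2-yl]-6-methyl-2-(4-methylpent-3-en-1-yl)nona-2,6-dienoic acid, via N-Boc imide 28 (not isolated), via lithium peroxycarboxylate 29 (not isolated)
Conditions: Boc2O, DMAP (cat.), MeCN, rt; concentrate; then LiOH, 30% H2O2, THF/H2O, 0 °C; Na2SO3; 1 M HCl to pH 3
Reagents that add atoms: hydrogen peroxide, OO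
Why: N-acylation with Boc2O twists and activates the secondary amide, so that hydroperoxide should attack the acyl carbonyl and expel the carbamate (activated-amide hydrolysis), and sulfite reduces the peroxy acid to the acid without change of olefin geometry.

Step 16
Reactants: 30 (2Z,6E)-9-[(R)-2,8-dimethyl-6-(triisopropylsilyloxy)-2H-chromen-2-yl]-6-methyl-2-(4-methylpent-3-en-1-yl)nona-2,6-dienoic acid
Product: 31 (R)-sargachromenol
Conditions: Bu4NF, THF, 0 °C to rt, under argon; then dilute HCl to pH 3
Reagents that add atoms: none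
Why: Fluoride-mediated cleavage of the aryl silyl ether should release the phenol under conditions that leave the chromene, both trisubstituted olefins and the acid untouched.

**Compound list**

1 | (R)-(−)-linalool | CC(C)=CCC[C@@](C)(O)C=C | starting material
2 | 5-bromo-2-fluoro-3-methylbenzaldehyde | O=Cc1cc(Br)cc(C)c1F | starting material
3 | potassium (R)-linaloolate | CC(C)=CCC[C@@](C)([O-])C=C.[K+] | intermediate
4 | (R)-5-bromo-2-[(3,7-dimethylocta-1,6-dien-3-yl)oxy]-3-methylbenzaldehyde | CC(C)=CCC[C@@](C)(Oc1c(C)cc(Br)cc1C=O)C=C | intermediate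
5 | (R)-5-bromo-2-[(3,7-dimethylocta-1,6-dien-3-yl)oxy]-1-ethenyl-3-methylbenzene | CC(C)=CCC[C@@](C)(Oc1c(C)cc(Br)cc1C=C)C=C | intermediate
6 | (R)-6-bromo-2,8-dimethyl-2-(4-methylpent-3-en-1-yl)-2H-chromene | CC(C)=CCC[C@]1(C)C=Cc2cc(Br)cc(C)c2O1 | intermediate
7 | [(R)-2,8-dimethyl-2-(4-methylpent-3-en-1-yl)-2H-chromen-6-yl]lithium | CC(C)=CCC[C@]1(C)C=Cc2cc([Li])cc(C)c2O1 | intermediate
8 | lithium trimethoxy[(R)-2,8-dimethyl-2-(4-methylpent-3-en-1-yl)-2H-chromen-6-yl]borate | CC(C)=CCC[C@]1(C)C=Cc2cc([B-](OC)(OC)OC)cc(C)c2O1.[Li+] | intermediate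
9 | (R)-2,8-dimethyl-2-(4-methylpent-3-en-1-yl)-2H-chromen-6-ol | CC(C)=CCC[C@]1(C)C=Cc2cc(O)cc(C)c2O1 | intermediate
10 | (R)-2,8-dimethyl-2-(4-methylpent-3-en-1-yl)-6-(triisopropylsilyloxy)-2H-chromene | CC(C)=CCC[C@]1(C)C=Cc2cc(O[Si](C(C)C)(C(C)C)C(C)C)cc(C)c2O1 | intermediate
11 | (E)-5-[(R)-2,8-dimethyl-6-(triisopropylsilyloxy)-2H-chromen-2-yl]-2-methylpent-2-en-1-ol | OC/C(C)=C/CC[C@]1(C)C=Cc2cc(O[Si](C(C)C)(C(C)C)C(C)C)cc(C)c2O1 | intermediate
12 | (E)-5-[(R)-2,8-dimethyl-6-(triisopropylsilyloxy)-2H-chromen-2-yl]-2-methylpent-2-enal | O=C/C(C)=C/CC[C@]1(C)C=Cc2cc(O[Si](C(C)C)(C(C)C)C(C)C)cc(C)c2O1 | intermediate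
13 | (R)-2,8-dimethyl-2-[(3E)-4-methylhexa-3,5-dien-1-yl]-6-(triisopropylsilyloxy)-2H-chromene | C=C/C(C)=C/CC[C@]1(C)C=Cc2cc(O[Si](C(C)C)(C(C)C)C(C)C)cc(C)c2O1 | intermediate
14 | 9-{(E)-6-[(R)-2,8-dimethyl-6-(triisopropylsilyloxy)-2H-chromen-2-yl]-3-methylhex-3-en-1-yl}-9-borabicyclo[3.3.1]nonane | C1CCC2CCCC1B2CC/C(C)=C/CC[C@]3(C)C=Cc4cc(O[Si](C(C)C)(C(C)C)C(C)C)cc(C)c4O3 | intermediate
15 | (E)-6-[(R)-2,8-dimethyl-6-(triisopropylsilyloxy)-2H-chromen-2-yl]-3-methylhex-3-en-1-ol | OCC/C(C)=C/CC[C@]1(C)C=Cc2cc(O[Si](C(C)C)(C(C)C)C(C)C)cc(C)c2O1 | intermediate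
16 | (R)-2-[(3E)-6-bromo-4-methylhex-3-en-1-yl]-2,8-dimethyl-6-(triisopropylsilyloxy)-2H-chromene | BrCC/C(C)=C/CC[C@]1(C)C=Cc2cc(O[Si](C(C)C)(C(C)C)C(C)C)cc(C)c2O1 | intermediate
17 | triethyl phosphonoacetate | CCOC(=O)CP(=O)(OCC)OCC | starting material
18 | 5-bromo-2-methylpent-2-ene | CC(C)=CCCBr | starting material
19 | sodium salt of triethyl phosphonoacetate | CCOC(=O)[CH-]P(=O)(OCC)OCC.[Na+] | intermediate
20 | ethyl 2-(diethoxyphosphoryl)-6-methylhept-5-enoate (racemic) | CCOC(=O)C(CCC=C(C)C)P(=O)(OCC)OCC | intermediate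
21 | ethyl 6-methyl-2-methylidenehept-5-enoate | CCOC(=O)C(=C)CCC=C(C)C | intermediate
22 | 6-methyl-2-methylidenehept-5-enoic acid | OC(=O)C(=C)CCC=C(C)C | intermediate
23 | 8-aminoquinoline | Nc1cccc2cccnc12 | starting material
24 | 6-methyl-2-methylidenehept-5-enoyl chloride | ClC(=O)C(=C)CCC=C(C)C | intermediate
25 | 6-methyl-2-methylidene-N-(quinolin-8-yl)hept-5-enamide | C=C(CCC=C(C)C)C(=O)Nc1cccc2cccnc12 | intermediate
26 | bromomagnesium amidate of 25 | C=C(CCC=C(C)C)C(=O)N([Mg]Br)c1cccc2cccnc12 | intermediate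
27 | (2Z,6E)-9-[(R)-2,8-dimethyl-6-(triisopropylsilyloxy)-2H-chromen-2-yl]-6-methyl-2-(4-methylpent-3-en-1-yl)-N-(quinolin-8-yl)nona-2,6-dienamide | CC(C)=CCC/C(=C/CC/C(C)=C/CC[C@]1(C)C=Cc2cc(O[Si](C(C)C)(C(C)C)C(C)C)cc(C)c2O1)C(=O)Nc1cccc2cccnc12 | intermediate
28 | tert-butyl N-acyl-N-(quinolin-8-yl)carbamate of 27 (N-Boc imide) | CC(C)=CCC/C(=C/CC/C(C)=C/CC[C@]1(C)C=Cc2cc(O[Si](C(C)C)(C(C)C)C(C)C)cc(C)c2O1)C(=O)N(C(=O)OC(C)(C)C)c1cccc2cccnc12 | intermediate
29 | lithium (2Z,6E)-9-[(R)-2,8-dimethyl-6-(triisopropylsilyloxy)-2H-chromen-2-yl]-6-methyl-2-(4-methylpent-3-en-1-yl)nona-2,6-dieneperoxoate | CC(C)=CCC/C(=C/CC/C(C)=C/CC[C@]1(C)C=Cc2cc(O[Si](C(C)C)(C(C)C)C(C)C)cc(C)c2O1)C(=O)O[O-].[Li+] | intermediate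
30 | (2Z,6E)-9-[(R)-2,8-dimethyl-6-(triisopropylsilyloxy)-2H-chromen-2-yl]-6-methyl-2-(4-methylpent-3-en-1-yl)nona-2,6-dienoic acid | CC(C)=CCC/C(=C/CC/C(C)=C/CC[C@]1(C)C=Cc2cc(O[Si](C(C)C)(C(C)C)C(C)C)cc(C)c2O1)C(=O)O | intermediate
31 | (R)-sargachromenol, (2Z,6E)-9-[(2R)-6-hydroxy-2,8-dimethyl-2H-chromen-2-yl]-6-methyl-2-(4-methylpent-3-en-1-yl)nona-2,6-dienoic acid | CC(C)=CCC/C(=C/CC/C(C)=C/CC[C@]1(C)C=Cc2cc(O)cc(C)c2O1)C(=O)O | target

**Step count and risks**

Total step count: 16. Longest linear sequence: 12 steps (steps 1 to 9, then 14, 15 and 16).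

The three steps most likely to fail:

Step 14. The bromide may be used up before it meets the ferracycle, by direct iron-catalysed coupling with the Grignard reagent or by β-hydride elimination back to the diene. The (E) geometry may also erode through reversible cyclisation of the homoallyl radical. The fallback sets out from diene 13 and forms the same bond by a two-electron cross-coupling. Hydroboration with 9-BBN gives borane 14, which would be coupled (Pd(dppf)Cl2, AsPh3, Cs2CO3, DMF/THF/H2O, rt, Suzuki–Miyaura) with (Z)-3-iodo-2-(4-methylpent-3-en-1-yl)prop-2-en-1-ol F2. This iodide would come from (4-methylpent-3-en-1-yl)magnesium bromide F1 (from 18 and Mg) by CuI-catalysed anti-carbomagnesiation of propargyl alcohol and iodinolysis with I2, the alkoxide chelate placing iodine cis to the CH2OH group. The coupled (2Z,6E)-allylic alcohol F3 would be oxidised with MnO2 to the (2Z)-enal F4 and then by Pinnick oxidation (NaClO2, NaH2PO4, 2-methylbut-2-ene, t-BuOH/H2O) to the acid, where the route is rejoined at 30.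

Step 1. The alkoxide may add reversibly to the formyl group and then transfer hydride (Cannizzaro- or Tishchenko-type redox), and substitution at a carbon flanked by two ortho substituents may be too slow to compete. The fallback sets out from 1 (as its alkoxide 3) and moves the activating group to a nitrile, which cannot enter such redox chemistry. SNAr on 5-bromo-2-fluoro-3-methylbenzonitrile (THF/DMF, rt) should give (R)-5-bromo-2-[(3,7-dimethylocta-1,6-dien-3-yl)oxy]-3-methylbenzonitrile F5. Reduction with i-Bu2AlH (toluene, −78 °C) and hydrolysis of the aldimine with dilute HCl returns the route at aldehyde 4.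

Step 15. Hydroperoxide may attack the carbamate carbonyl instead of the hindered acyl carbonyl and so return the amide, it may add in conjugate fashion to the activated acrylimide, and the Z olefin may isomerise under the basic conditions. The fallback sets out from 27, separates C–N cleavage from acid formation and avoids peroxide. The N-Boc imide 28 is isolated and opened with NaOMe in MeOH/THF at 0 °C to the methyl ester F6, which is saponified with LiOH in THF/MeOH/H2O to rejoin the route at 30.

Further compounds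

F1 | step 14 | (4-methylpent-3-en-1-yl)magnesium bromide | CC(C)=CCC[Mg]Br
F2 | step 14 | (Z)-3-iodo-2-(4-methylpent-3-en-1-yl)prop-2-en-1-ol | OC/C(CCC=C(C)C)=C\I
F3 | step 14 | (2Z,6E)-9-[(R)-2,8-dimethyl-6-(triisopropylsilyloxy)-2H-chromen-2-yl]-6-methyl-2-(4-methylpent-3-en-1-yl)nona-2,6-dien-1-ol | CC(C)=CCC/C(=C/CC/C(C)=C/CC[C@]1(C)C=Cc2cc(O[Si](C(C)C)(C(C)C)C(C)C)cc(C)c2O1)CO
F4 | step 14 | (2Z,6E)-9-[(R)-2,8-dimethyl-6-(triisopropylsilyloxy)-2H-chromen-2-yl]-6-methyl-2-(4-methylpent-3-en-1-yl)nona-2,6-dienal | CC(C)=CCC/C(=C/CC/C(C)=C/CC[C@]1(C)C=Cc2cc(O[Si](C(C)C)(C(C)C)C(C)C)cc(C)c2O1)C=O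
F5 | step 1 | (R)-5-bromo-2-[(3,7-dimethylocta-1,6-dien-3-yl)oxy]-3-methylbenzonitrile | CC(C)=CCC[C@@](C)(Oc1c(C)cc(Br)cc1C#N)C=C
F6 | step 15 | methyl (2Z,6E)-9-[(R)-2,8-dimethyl-6-(triisopropylsilyloxy)-2H-chromen-2-yl]-6-methyl-2-(4-methylpent-3-en-1-yl)nona-2,6-dienoate | CC(C)=CCC/C(=C/CC/C(C)=C/CC[C@]1(C)C=Cc2cc(O[Si](C(C)C)(C(C)C)C(C)C)cc(C)c2O1)C(=O)OC
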